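The aromatic ring is disconnected at C8a–C8 and C6–C7. The benzene ring (C4a, C5, C6, C7, C8, C8a) has no stereocentre and carries the carboxyl and two hydroxyls on the adjacent carbons C6, C7 and C8, so it is built last. An inverse-demand Diels–Alder addition of 1,1,2-trimethoxyethene to a ring-fused 3-carbomethoxy-2-pyrone, then loss of CO2 and methanol, gives the fully substituted arene in one operation. The precursor is that pyrone fused to the trans-1,4-disubstituted cyclohexane (a p-menthane from (R)-carvone), already holding the C1 methyl, the C4 side chain with C11 and C15 set, and both primary alcohols as pivalates.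

Key step: step 12

Numbering used: tetralin C1 (methyl), C4 (side chain), C4a, C5 (aromatic CH), C6 (carboxyl), C7 and C8 (hydroxyls), C8a; side chain C11 (hydroxymethyl C18), C12 to C14, C15 (methyl and hydroxymethyl C16).
Stereochemistry read from the target: 1R, 4S, 11S, 15S, with the C1 methyl and C4 side chain trans; C5 of (R)-carvone becomes C4, its descriptor changing only through CIP priorities.
Protecting groups: the two primary alcohols pass through the key step as pivalates, not silyl ethers, because BBr3 can turn primary silyl ethers (through their borates) into alkyl bromides; β-branched pivalates should survive it and leave in the final saponification.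
C13–C16 unit: it is taken from (R)-3-bromo-2-methylpropan-1-ol, so that no epimerisable aldehyde lies on the way.
Assumption: 1,1,2-trimethoxyethene (21) is treated as a purchasable, distillable ketene acetal.

Step 1
Reactants: 1 (R)-carvone
Product: 3 (2R,5R)-2-methyl-5-(prop-1-en-2-yl)cyclohexan-1-one (trans-dihydrocarvone), via lithium enolate 2 (not isolated)
Conditions: LiBH(s-Bu)3 (L-Selectride), THF, −78 °C; then aq. NH4Cl, −78 → 0 °C
Reagents that add atoms: none
Why: Conjugate (1,4-) hydride reduction of the β-unsubstituted enone gives enolate 2, and axial protonation places the C2 methyl (future C1) equatorial and trans to the equatorial C5 substituent (future C4), which is also the thermodynamically favoured arrangement; any minor cis epimer should be removable by chromatography.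

Step 2
Reactants: 3 trans-dihydrocarvone
Product: 4 (6R,9R)-6-methyl-9-(prop-1-en-2-yl)-1,4-dioxaspiro[4.5]decane
Conditions: TMSOCH2CH2OTMS, TMSOTf (5 mol%), CH2Cl2, −78 → −20 °C; pyridine quench
Reagents that add atoms: 1,2-bis(trimethylsilyloxy)ethane, C[Si](C)(C)OCCO[Si](C)(C)C
Why: TMSOTf-catalysed ketalisation (Noyori conditions) is aprotic and cold, so the ketone is masked for the Grignard step without enolisation at the methyl-bearing carbon and without touching the isopropenyl group.

Step 3
Reactants: 4 dioxolane of trans-dihydrocarvone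
Product: 5 (6R,9R)-9-(3-chloroprop-1-en-2-yl)-6-methyl-1,4-dioxaspiro[4.5]decane
Conditions: Ca(OCl)2, CO2 (solid), CH2Cl2/H2O, 0 °C
Reagents that add atoms: calcium hypochlorite, [Ca+2].[O-]Cl.[O-]Cl
Why: Ene-type allylic chlorination: HOCl formed in the flask delivers electrophilic chlorine to the terminal CH2 and loss of a methyl proton restores a 1,1-disubstituted alkene, while the near-neutral carbonate-buffered medium spares the dioxolane.

Step 4
Reactants: 6 (R)-3-bromo-2-methylpropan-1-ol
Product: 7 (R)-(3-bromo-2-methylpropoxy)(tert-butyl)dimethylsilane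
Conditions: TBSCl, imidazole, CH2Cl2, 0 → 25 °C
Reagents that add atoms: tert-butyldimethylsilyl chloride, CC(C)(C)[Si](C)(C)Cl
Why: Routine silylation of a primary alcohol; the purchased stereocentre (future C15) is not involved.

Step 5
Reactants: 7 silylated bromo alcohol
Product: 9 (S)-4-[(tert-butyldimethylsilyl)oxy]-3-methylbutan-1-ol, via Grignard reagent 8 (not isolated)
Conditions: Mg, THF, 45 °C; then (CH2O)n, 0 → 25 °C; aq. NH4Cl
Reagents that add atoms: formaldehyde (as paraformaldehyde), C=O
Why: Grignard addition to formaldehyde lengthens the chain by one carbon (future C13); the stereocentre is β to magnesium and cannot epimerise, its descriptor changing from R to S only by CIP priority.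

Step 6
Reactants: 9 homologated alcohol
Product: 10 (S)-(4-bromo-2-methylbutoxy)(tert-butyl)dimethylsilane
Conditions: CBr4, PPh3, CH2Cl2, 0 °C
Reagents that add atoms: carbon tetrabromide, BrC(Br)(Br)Br
Why: Appel bromination, an SN2 displacement at an unhindered primary carbon under neutral conditions that a silyl ether tolerates.

Step 7
Reactants: 10 (S)-(4-bromo-2-methylbutoxy)(tert-butyl)dimethylsilane; 5 allylic chloride
Product: 12 tert-butyldimethyl({(2S)-2-methyl-6-[(6R,9R)-6-methyl-1,4-dioxaspiro[4.5]decan-9-yl]hept-6-en-1-yl}oxy)silane, via Grignard reagent 11 (not isolated)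
Conditions: 10, Mg, THF, 45 °C; then 5, Li2CuCl4 (3 mol%), THF, −20 → 0 °C
Reagents that add atoms: none
Why: Copper-catalysed cross-coupling of a primary alkyl Grignard reagent with an allylic chloride forms C12–C13; because the allyl unit is 2-substituted with two like CH2 termini, direct and allylically transposed substitution give the same alkene, and ketal and silyl ether are inert.

Step 8
Reactants: 12 1,1-disubstituted alkene
Product: 14 (2S,6S)-7-[(tert-butyldimethylsilyl)oxy]-6-methyl-2-[(6R,9R)-6-methyl-1,4-dioxaspiro[4.5]decan-9-yl]heptan-1-ol, via pinacol boronate 13 (not isolated)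
Conditions: CuCl (5 mol%), (R)-DTBM-SEGPHOS (5.5 mol%), NaOt-Bu (10 mol%), HBpin, THF, 25 °C; then aq. NaOH, H2O2, 0 → 25 °C
Reagents that add atoms: hydrogen peroxide, OO
Why: Ligand-controlled copper hydride hydroboration of an unactivated 1,1-disubstituted alkene: hydride goes to C11 and copper to terminal C18, the bulky chiral bisphosphine selecting the alkene face by telling the ring carbon from the CH2 chain, so C11 is set (S) by the catalyst (the ligand antipode is the control element and would be exchanged if the substrate bias opposed it); exchange with HBpin and oxidation with retention give the primary alcohol.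

Step 9
Reactants: 14 silyl ether ketal alcohol
Product: 15 (2R,5R)-5-[(2S,6S)-1,7-dihydroxy-6-methylheptan-2-yl]-2-methylcyclohexan-1-one
Conditions: 1 M HCl, THF, 25 °C
Reagents that add atoms: water, O
Why: Aqueous acid hydrolyses the dioxolane and the primary silyl ether in one operation; the methyl-bearing carbon is α to the freed ketone, but its trans arrangement is the favoured one, so brief exposure should not erode it.

Step 10
Reactants: 15 keto diol
Product: 16 (2S,6S)-2-methyl-6-[(1R,4R)-4-methyl-3-oxocyclohexyl]heptane-1,7-diyl bis(2,2-dimethylpropanoate)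
Conditions: PivCl, pyridine, DMAP (10 mol%), CH2Cl2, 0 → 25 °C
Reagents that add atoms: pivaloyl chloride, CC(C)(C)C(=O)Cl
Why: Nucleophile-catalysed acylation of both primary alcohols; pivalates have no α-hydrogen and are hindered, so they should tolerate the amide base of step 11, the heat of step 12 and BBr3 in step 13.

Step 11
Reactants: 16 keto bis-pivalate; 17 dimethyl (methoxymethylene)malonate
Product: 20 methyl (5S,8R)-8-methyl-5-[(2S,6S)-6-methyl-1,7-bis(pivaloyloxy)heptan-2-yl]-2-oxo-5,6,7,8-tetrahydro-2H-chromene-3-carboxylate, via lithium enolate 18 (not isolated), via alkylidenemalonate 19 (not isolated)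
Conditions: LiN(i-Pr)2 (LDA, 1.05 equiv), THF, −78 °C; then 17, −78 → 25 °C; 1 M HCl quench
Reagents that add atoms: none
Why: Kinetic deprotonation by the hindered amide occurs at the ring CH2 (future C4a) and not at the methyl-bearing carbon, the enolate adds to 17 with loss of methoxide (conjugate addition–elimination), and methoxide-triggered enolisation with O-acylation by the cis ester closes the 2-pyrone (known pyrone annulation of ketone enolates); the future C1 and C4 centres are not touched.

Step 12
Reactants: 20 fused 3-carbomethoxy-2-pyrone; 21 1,1,2-trimethoxyethene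
Product: 24 methyl (5R,8S)-3,4-dimethoxy-5-methyl-8-[(2S,6S)-6-methyl-1,7-bis(pivaloyloxy)heptan-2-yl]-5,6,7,8-tetrahydronaphthalene-2-carboxylate, via bicyclic lactone 22 (not isolated), via cyclohexadiene 23 (not isolated)
Conditions: 21 (4 equiv), toluene, 130 °C, sealed tube, argon
Reagents that add atoms: none
Why: The lactone and ester carbonyls lower the LUMO of the pyrone diene and the three methoxy groups raise the HOMO of the alkene, so a concerted but asynchronous inverse-demand [4+2] addition across the pyrone termini (C8a and C6) should give bridged lactone 22. Cycloreversion then expels CO2 to leave diene 23, and thermal 1,2-elimination of methanol across C7–C8 aromatises it; the closest known reaction type is the benzannulation of 3-carbomethoxy-2-pyrones with ketene acetals. The benzene ring (C4a, C5, C6, C7, C8, C8a) is closed by intermolecular cycloaddition, both new bonds (C8a–C8 and C6–C7) forming in the pericyclic event rather than by cyclisation of a tethered chain. No new stereocentre remains, since the sp3 centres of 22 and 23 are erased on aromatisation, and C1, C4, C11 and C15 lie outside the reacting π-system and are not epimerised under neutral thermal conditions. The selectivity required is regiochemical: the nucleophilic MeO–CH terminus must bond to C8a and the acetal carbon to C6, which is secured because the oxygen-bearing C8a, vinylogous to both carbonyls, is the most electrophilic diene carbon and the CH terminus carries the largest HOMO coefficient. The pivalates and the methyl ester are spectators.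

Step 13
Reactants: 24 dimethoxy ester
Product: 25 methyl (5R,8S)-3,4-dihydroxy-5-methyl-8-[(2S,6S)-6-methyl-1,7-bis(pivaloyloxy)heptan-2-yl]-5,6,7,8-tetrahydronaphthalene-2-carboxylate
Conditions: BBr3 (6 equiv), CH2Cl2, −78 → 0 °C; aq. NaHCO3 work-up
Reagents that add atoms: none
Why: Lewis-acid ether cleavage: BBr3 complexes each aryl ether oxygen and bromide removes the methyl group by SN2, the C7 ether being activated by chelation to the ester and the C8 ether by formation of the cyclic catechol borate, while the β-branched pivalates give no alkoxy–boron species that could go on to an alkyl bromide.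

Step 14
Reactants: 25 catechol ester bis-pivalate
Product: 26 (5R,8S)-8-[(2S,6S)-1,7-dihydroxy-6-methylheptan-2-yl]-3,4-dihydroxy-5-methyl-5,6,7,8-tetrahydronaphthalene-2-carboxylic acid (CNP0255074.1)
Conditions: aq. KOH (excess), MeOH, 65 °C, degassed, argon; then 1 M HCl to pH 2
Reagents that add atoms: potassium hydroxide, [K+].[OH-]
Why: Saponification (acyl–oxygen cleavage by hydroxide) removes the methyl ester and both pivalates together; no stereocentre is α to a carbonyl, and exclusion of oxygen protects the catechol dianion.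

Compound list
1 | (R)-carvone, (5R)-2-methyl-5-(prop-1-en-2-yl)cyclohex-2-en-1-one | CC(=C)[C@@H]1CC=C(C)C(=O)C1 | starting material
2 | lithium (5R)-2-methyl-5-(prop-1-en-2-yl)cyclohex-1-en-1-olate | CC(=C)[C@@H]1CCC(C)=C([O-])C1.[Li+] | intermediate (not isolated)
3 | (2R,5R)-2-methyl-5-(prop-1-en-2-yl)cyclohexan-1-one (trans-dihydrocarvone) | CC(=C)[C@@H]1CC[C@@H](C)C(=O)C1 | intermediate
4 | (6R,9R)-6-methyl-9-(prop-1-en-2-yl)-1,4-dioxaspiro[4.5]decane | CC(=C)[C@@H]1CC[C@@H](C)C2(OCCO2)C1 | intermediate
5 | (6R,9R)-9-(3-chloroprop-1-en-2-yl)-6-methyl-1,4-dioxaspiro[4.5]decane | ClCC(=C)[C@@H]1CC[C@@H](C)C2(OCCO2)C1 | intermediate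
6 | (R)-3-bromo-2-methylpropan-1-ol | C[C@H](CO)CBr | starting material
7 | (R)-(3-bromo-2-methylpropoxy)(tert-butyl)dimethylsilane | C[C@H](CO[Si](C)(C)C(C)(C)C)CBr | intermediate
8 | [(2R)-3-[(tert-butyldimethylsilyl)oxy]-2-methylpropyl]magnesium bromide | C[C@H](CO[Si](C)(C)C(C)(C)C)C[Mg]Br | intermediate (not isolated)
9 | (S)-4-[(tert-butyldimethylsilyl)oxy]-3-methylbutan-1-ol | C[C@H](CO[Si](C)(C)C(C)(C)C)CCO | intermediate
10 | (S)-(4-bromo-2-methylbutoxy)(tert-butyl)dimethylsilane | C[C@H](CO[Si](C)(C)C(C)(C)C)CCBr | intermediate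
11 | [(3S)-4-[(tert-butyldimethylsilyl)oxy]-3-methylbutyl]magnesium bromide | C[C@H](CO[Si](C)(C)C(C)(C)C)CC[Mg]Br | intermediate (not isolated)
12 | tert-butyldimethyl({(2S)-2-methyl-6-[(6R,9R)-6-methyl-1,4-dioxaspiro[4.5]decan-9-yl]hept-6-en-1-yl}oxy)silane | C[C@H](CO[Si](C)(C)C(C)(C)C)CCCC(=C)[C@@H]1CC[C@@H](C)C2(OCCO2)C1 | intermediate
13 | C18 pinacol boronate corresponding to alcohol 14 (Bpin in place of OH, all stereocentres as in 14) | C[C@H](CO[Si](C)(C)C(C)(C)C)CCC[C@H](CB3OC(C)(C)C(C)(C)O3)[C@@H]1CC[C@@H](C)C2(OCCO2)C1 | intermediate (not isolated)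
14 | (2S,6S)-7-[(tert-butyldimethylsilyl)oxy]-6-methyl-2-[(6R,9R)-6-methyl-1,4-dioxaspiro[4.5]decan-9-yl]heptan-1-ol | C[C@H](CO[Si](C)(C)C(C)(C)C)CCC[C@H](CO)[C@@H]1CC[C@@H](C)C2(OCCO2)C1 | intermediate
15 | (2R,5R)-5-[(2S,6S)-1,7-dihydroxy-6-methylheptan-2-yl]-2-methylcyclohexan-1-one | C[C@H](CO)CCC[C@H](CO)[C@@H]1CC[C@@H](C)C(=O)C1 | intermediate
16 | (2S,6S)-2-methyl-6-[(1R,4R)-4-methyl-3-oxocyclohexyl]heptane-1,7-diyl bis(2,2-dimethylpropanoate) | C[C@H](COC(=O)C(C)(C)C)CCC[C@H](COC(=O)C(C)(C)C)[C@@H]1CC[C@@H](C)C(=O)C1 | intermediate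
17 | dimethyl (methoxymethylene)malonate | COC=C(C(=O)OC)C(=O)OC | starting material
18 | lithium enolate of 16, formed toward the ring CH2 next to the side-chain-bearing carbon (stereocentres as in 16) | C[C@H](COC(=O)C(C)(C)C)CCC[C@H](COC(=O)C(C)(C)C)[C@@H]1CC[C@@H](C)C([O-])=C1.[Li+] | intermediate (not isolated)
19 | ketone 16 carrying a 2,2-bis(methoxycarbonyl)vinyl group on that ring carbon (configuration there undefined, other stereocentres as in 16) | C[C@H](COC(=O)C(C)(C)C)CCC[C@H](COC(=O)C(C)(C)C)[C@@H]1CC[C@@H](C)C(=O)C1C=C(C(=O)OC)C(=O)OC | intermediate (not isolated)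
20 | methyl (5S,8R)-8-methyl-5-[(2S,6S)-6-methyl-1,7-bis(pivaloyloxy)heptan-2-yl]-2-oxo-5,6,7,8-tetrahydro-2H-chromene-3-carboxylate | C[C@H](COC(=O)C(C)(C)C)CCC[C@H](COC(=O)C(C)(C)C)[C@@H]1CC[C@@H](C)C2=C1C=C(C(=O)OC)C(=O)O2 | intermediate
21 | 1,1,2-trimethoxyethene | COC=C(OC)OC | starting material
22 | bridged 2-oxabicyclo[2.2.2]oct-5-en-3-one cycloadduct of 20 and 21 (new sp3 centres undefined) | C[C@H](COC(=O)C(C)(C)C)CCC[C@H](COC(=O)C(C)(C)C)[C@@H]1CC[C@@H](C)C23OC(=O)C(C(=O)OC)(C=C12)C(OC)(OC)C3OC | intermediate (not isolated)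
23 | 7,7,8-trimethoxy-7,8-dihydro precursor of 24 (cyclohexa-1,3-diene, C8 undefined) | C[C@H](COC(=O)C(C)(C)C)CCC[C@H](COC(=O)C(C)(C)C)[C@@H]1CC[C@@H](C)C2=C1C=C(C(=O)OC)C(OC)(OC)C2OC | intermediate (not isolated)
24 | methyl (5R,8S)-3,4-dimethoxy-5-methyl-8-[(2S,6S)-6-methyl-1,7-bis(pivaloyloxy)heptan-2-yl]-5,6,7,8-tetrahydronaphthalene-2-carboxylate | C[C@H](COC(=O)C(C)(C)C)CCC[C@H](COC(=O)C(C)(C)C)[C@@H]1CC[C@@H](C)c2c1cc(C(=O)OC)c(OC)c2OC | intermediate
25 | methyl (5R,8S)-3,4-dihydroxy-5-methyl-8-[(2S,6S)-6-methyl-1,7-bis(pivaloyloxy)heptan-2-yl]-5,6,7,8-tetrahydronaphthalene-2-carboxylate | C[C@H](COC(=O)C(C)(C)C)CCC[C@H](COC(=O)C(C)(C)C)[C@@H]1CC[C@@H](C)c2c1cc(C(=O)OC)c(O)c2O | intermediate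
26 | (5R,8S)-8-[(2S,6S)-1,7-dihydroxy-6-methylheptan-2-yl]-3,4-dihydroxy-5-methyl-5,6,7,8-tetrahydronaphthalene-2-carboxylic acid | C[C@H](CO)CCC[C@H](CO)[C@@H]1CC[C@@H](C)c2c1cc(C(=O)O)c(O)c2O | target

Total step count: 14 (steps 4 to 6 build the side-chain branch).
Longest linear sequence: 11 steps (steps 1 to 3 and 7 to 14 from (R)-carvone; the branch from 6 is equally long).

Steps most likely to fail

1. Step 12. What may go wrong: slow bond formation between the fully substituted C8a terminus (next to the C1 methyl) and the substituted CH(OMe) terminus of 21, so that thermal oligomerisation of the ketene acetal or incomplete loss of methanol competes. The fallback sets out from 20 and comes back to the route at 26. The unhindered, commercial 1,1-dimethoxyethene is used in the same thermal cycloaddition (toluene, 120 °C) and should give the C8-unsubstituted methyl 7-methoxy ester F1. BCl3 (CH2Cl2, −78 → 0 °C) then cleaves the methoxy group chelated to the ester to give the salicylate F2. N-Bromosuccinimide (MeCN, 0 °C) brominates the only free position ortho to the phenol, C8, the para position being the ring fusion, to give the bromophenol F3. Copper-catalysed hydroxylation (CuI, KOH, DMSO/H2O, 110 °C, argon) replaces bromide by hydroxyl and hydrolyses the three esters in the same operation, giving 26 after acidification.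

2. Step 8. What may go wrong: poor facial selectivity at C11, because the catalyst must tell the ring from a CH2 chain and may be mismatched with the neighbouring C4 centre. The fallback sets out from 12 and comes back at 14. Uncatalysed hydroboration with 9-BBN (THF, 25 °C) gives the B-alkyl-9-borabicyclo[3.3.1]nonane adduct F4, which NaOH/H2O2 oxidises to 14 and its C11 epimer F5. These are diastereomers and would be separated by chromatography (preparative HPLC if needed). F5 is recycled by Dess–Martin oxidation to the aldehyde F6, equilibration at C11 with DBU and NaBH4 reduction back to the separable pair of alcohols.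

3. Step 11. What may go wrong: sluggish C-alkylation at the enolate carbon next to the branched side chain, proton transfer that moves the enolate toward the methyl-bearing carbon, or acyl transfer from the nearby pivalate. The fallback sets out from 16 and comes back at 20. The kinetic enolate is trapped (LiN(i-Pr)2, TMSCl, THF, −78 °C) as the trimethylsilyl enol ether F7, which is isolated. A ZnBr2-promoted Mukaiyama–Michael addition–elimination with 17 (CH2Cl2, −20 → 25 °C) then gives alkylidenemalonate 19, this time isolated. Heating 19 with catalytic TsOH in toluene closes the lactone to 20.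

Further compounds
F1 | step 12 | methyl (5R,8S)-3-methoxy-5-methyl-8-[(2S,6S)-6-methyl-1,7-bis(pivaloyloxy)heptan-2-yl]-5,6,7,8-tetrahydronaphthalene-2-carboxylate | C[C@H](COC(=O)C(C)(C)C)CCC[C@H](COC(=O)C(C)(C)C)[C@@H]1CC[C@@H](C)c2c1cc(C(=O)OC)c(OC)c2
F2 | step 12 | methyl (5R,8S)-3-hydroxy-5-methyl-8-[(2S,6S)-6-methyl-1,7-bis(pivaloyloxy)heptan-2-yl]-5,6,7,8-tetrahydronaphthalene-2-carboxylate | C[C@H](COC(=O)C(C)(C)C)CCC[C@H](COC(=O)C(C)(C)C)[C@@H]1CC[C@@H](C)c2c1cc(C(=O)OC)c(O)c2
F3 | step 12 | methyl (5R,8S)-4-bromo-3-hydroxy-5-methyl-8-[(2S,6S)-6-methyl-1,7-bis(pivaloyloxy)heptan-2-yl]-5,6,7,8-tetrahydronaphthalene-2-carboxylate | C[C@H](COC(=O)C(C)(C)C)CCC[C@H](COC(=O)C(C)(C)C)[C@@H]1CC[C@@H](C)c2c1cc(C(=O)OC)c(O)c2Br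
F4 | step 8 | B-alkyl-9-borabicyclo[3.3.1]nonane adduct of 12 (boron on C18, both C11 configurations) | C[C@H](CO[Si](C)(C)C(C)(C)C)CCCC(CB3C4CCCC3CCC4)[C@@H]1CC[C@@H](C)C2(OCCO2)C1
F5 | step 8 | (2R,6S)-7-[(tert-butyldimethylsilyl)oxy]-6-methyl-2-[(6R,9R)-6-methyl-1,4-dioxaspiro[4.5]decan-9-yl]heptan-1-ol (C11 epimer of 14) | C[C@H](CO[Si](C)(C)C(C)(C)C)CCC[C@@H](CO)[C@@H]1CC[C@@H](C)C2(OCCO2)C1
F6 | step 8 | (6S)-7-[(tert-butyldimethylsilyl)oxy]-6-methyl-2-[(6R,9R)-6-methyl-1,4-dioxaspiro[4.5]decan-9-yl]heptanal (C2 epimerisable) | C[C@H](CO[Si](C)(C)C(C)(C)C)CCCC(C=O)[C@@H]1CC[C@@H](C)C2(OCCO2)C1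
F7 | step 11 | trimethylsilyl enol ether of 16 (enol double bond toward the ring CH2, stereocentres as in 16) | C[C@H](COC(=O)C(C)(C)C)CCC[C@H](COC(=O)C(C)(C)C)[C@@H]1CC[C@@H](C)C(O[Si](C)(C)C)=C1
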